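**Assumption:** dehydrocostus lactone (a bulk costus-root isolate sold as a catalogue compound) is taken as the cheap commercial starting material; guaiane locants are used, unprimed for the hydroxylated half and primed for the spiro half of the target.

## Retrosynthetic overview

1. Target 8 ⇒ diosphenol 6 (hydroxylated half) + dehydrozaluzanin C 3 (spiro half), cutting C2–C4' and C14–C15' of the spiro-cyclohexene.
2. C2–C4' links two ketone α-carbons; C2 is therefore used as an acceptor (the α-oxo carbonyl of a 2,3-dione, a hydroxy-enolonium equivalent) and C4' as the enolate released when C14 adds to C15' in a vinylogous Michael step.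
3. 6 ⇒ α-ketol 5 ⇒ 3 (α'-hydroxylation, then oxidation in the coupling flask); 3 ⇒ 2 ⇒ 1 (allylic oxidation of dehydrocostus lactone).
4. Ring order: both 5/7/5 guaianolide tricycles come intact from 1; the only ring built is the spiro-cyclohexene, formed last.

## Route

**Step 1**
Reactants: 1 dehydrocostus lactone (guaia-4(15),10(14),11(13)-trien-12,6-olide; H-1α, H-5α, H-6β, H-7α)
Product: 2 3-epizaluzanin C (3α-hydroxy, 3R)
Conditions: SeO2 (0.5 equiv), t-BuOOH (2 equiv, decane solution), CH2Cl2, 0 °C → rt
Reagents that add atoms: tert-butyl hydroperoxide, CC(C)(C)OO (terminal source of the new oxygen, relayed by catalytic selenium dioxide, O=[Se]=O)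
Why: Catalytic SeO2/TBHP allylic hydroxylation (ene reaction then [2,3]-shift) attacks the cyclopentane CH2 next to the C4=C15 methylene rather than the cycloheptane CH2 or the electron-poor lactone methylene, and delivers oxygen to the convex α-face; this centre is erased in step 2, so any 3β-epimer or over-oxidised 3 is carried along.

**Step 2**
Reactants: 2 3-epizaluzanin C
Product: 3 dehydrozaluzanin C (3-oxo-guaia-4(15),10(14),11(13)-trien-12,6-olide)
Conditions: Dess–Martin periodinane (1.3 equiv), CH2Cl2, 0 °C → rt
Reagents that add atoms: none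
Why: Dess–Martin oxidation of the secondary allylic alcohol gives the α-methylene cyclopentanone without base or heat, so the three Michael-acceptor olefins and the C1/C5 ring-fusion centres are untouched.

**Step 3**
Reactants: 3 dehydrozaluzanin C
Product: 5 2α-hydroxy-dehydrozaluzanin C (2R; OH cis to H-1), via potassium dienolate 4 (not isolated)
Conditions: KHMDS (1.05 equiv), THF, −78 °C (3 added to base); 2-(phenylsulfonyl)-3-phenyloxaziridine (1.3 equiv), −78 °C; AcOH quench
Reagents that add atoms: Davis oxaziridine (2-(phenylsulfonyl)-3-phenyloxaziridine), O=S(=O)(c1ccccc1)N1OC1c1ccccc1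
Why: Only C2 can be deprotonated (C4 is sp2), and Davis hydroxylation of the potassium cross-conjugated enolate (α'-hydroxylation of an enone) occurs on the convex α-face anti to the C1–C10 bond; the new centre is only a relay and is erased in step 4.

**Step 4**
Reactants: 5 2α-hydroxy-dehydrozaluzanin C; 3 dehydrozaluzanin C (2.5 equiv)
Product: 8 CNP0269880.2 (target spiro dimer), via diosphenol 6 (not isolated), via Michael enolate 7 (not isolated)
Conditions: 5, Dess–Martin periodinane (1.1 equiv), CH2Cl2, 0 °C, 30 min; then 3, Et3N (5 equiv), 0 °C → rt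
Reagents that add atoms: none
Why: Dess–Martin oxidation turns the ketol into the 2,3-dione (diosphenol 6), which converts C2 — like C4' a ketone α-carbon and normally a donor — into an acceptor (α-oxo carbonyl, a hydroxy-enolonium equivalent); Et3N then forms the diosphenolate, whose γ-carbon C14 adds to the exocyclic enone of 3 (vinylogous Michael addition, favoured over the less electrophilic lactone methylenes), and the C4' enolate so released closes onto C2 (intramolecular aldol, overall a base-mediated formal [4+2] annulation), bonding on the convex α-face of the cis-hydroazulenone (anti to C6', sets C4') and on the face of the flat ene-dione anti to H-5 (sets C2, OH α), with the reversible aldol expected to funnel to this natural-type spiro isomer.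

## Compound list

1 | dehydrocostus lactone | C=C1CC[C@H]2C(=C)CC[C@H]3C(=C)C(=O)O[C@@H]3[C@H]21 | starting material
2 | 3-epizaluzanin C (3α-hydroxy) | C=C1[C@H](O)C[C@H]2C(=C)CC[C@H]3C(=C)C(=O)O[C@@H]3[C@H]21 | intermediate
3 | dehydrozaluzanin C (3-ketone) | C=C1C(=O)C[C@H]2C(=C)CC[C@H]3C(=C)C(=O)O[C@@H]3[C@H]21 | intermediate
4 | potassium C2=C3 dienolate of 3 | C=C1C([O-])=C[C@H]2C(=C)CC[C@H]3C(=C)C(=O)O[C@@H]3[C@H]21.[K+] | intermediate
5 | 2α-hydroxy-dehydrozaluzanin C | C=C1C(=O)[C@H](O)[C@H]2C(=C)CC[C@H]3C(=C)C(=O)O[C@@H]3[C@H]21 | intermediate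
6 | diosphenol (2-hydroxy-3-oxo-guaia-1,4(15),10(14),11(13)-tetraen-12,6-olide; enol form of the 2,3-dione) | C=C1C(=O)C(O)=C2C(=C)CC[C@H]3C(=C)C(=O)O[C@@H]3[C@H]21 | intermediate
7 | triethylammonium C3'-enolate of the C14–C15' Michael adduct (unprimed half 1(10)-ene-2,3-dione) | C=C1C(=O)C(=O)C3=C(CC[C@H]4C(=C)C(=O)O[C@@H]4[C@@H]13)CCC1=C([O-])C[C@H]2C(=C)CC[C@H]3C(=C)C(=O)O[C@@H]3[C@H]21.CC[NH+](CC)CC | intermediate
8 | CNP0269880.2 (2α-OH cis to H-5, C2–C4' bond β; at spiro C4' the C2 substituent is α, cis to H-5', and C15' is β) | C=C1C(=O)[C@]2(O)C3=C(CC[C@H]4C(=C)C(=O)O[C@@H]4[C@@H]13)CC[C@]21C(=O)C[C@H]2C(=C)CC[C@H]3C(=C)C(=O)O[C@@H]3[C@H]21 | target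

## Totals and risks

Total step count: 4. Longest linear sequence: 4 (1 → 2 → 3 → 5 → 8; compound 3 is used twice).

**Step 4 (most likely to fail).** The free diosphenol may self-condense, the diosphenolate may react at O or C1, the product's own enone may react again, and the stepwise ring closure may not give the required facial pairing. The fallback sets out from 5 and returns at 8. Oxidise 5 with Dess–Martin periodinane and trap the diosphenol in the same flask with TBSOTf/2,6-lutidine as the isolable 2-(tert-butyldimethylsilyloxy) dienone F1. Heat F1 with 3 (toluene, 60–80 °C, BHT) in a concerted [4+2] cycloaddition of the 1-silyloxydiene, which enforces suprafacial bonding at C2 and C14 and gives the 2-O-TBS ether of the target F2. HF·pyridine (THF, 0 °C) then frees the tertiary alcohol to give 8.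

**Step 3.** The enolate may add to a second molecule of 3 or to the sulfonimine by-product. The fallback sets out from 3 and returns at 5. Soft enolisation (TMSOTf, Et3N, CH2Cl2, 0 °C) gives the 2-trimethylsilyloxy diene F3. Rubottom oxidation with dimethyldioxirane (acetone, −78 °C) gives the silyloxy-oxirane F4, which opens with silyl migration to the 2α-trimethylsilyloxy ketone F5. Citric acid in MeOH removes the silyl group and gives 5.

**Step 1.** Regioselectivity (C3 versus C9) and over-oxidation limit the yield. The fallback sets out from 1 and returns at 3: direct allylic C–H oxidation to the enone with CrO3·3,5-dimethylpyrazole (CH2Cl2, −20 °C), which skips alcohol 2 and makes no new compound (F0).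

## Further compounds

F1 | step 4 | 2-(tert-butyldimethylsilyloxy) dienone (TBS ether of 6) | C=C1C(=O)C(O[Si](C)(C)C(C)(C)C)=C2C(=C)CC[C@H]3C(=C)C(=O)O[C@@H]3[C@H]21
F2 | step 4 | 2-O-TBS ether of the target | C=C1C(=O)[C@]2(O[Si](C)(C)C(C)(C)C)C3=C(CC[C@H]4C(=C)C(=O)O[C@@H]4[C@@H]13)CC[C@]21C(=O)C[C@H]2C(=C)CC[C@H]3C(=C)C(=O)O[C@@H]3[C@H]21
F3 | step 3 | 2-trimethylsilyloxy diene (TMS dienol ether of 3) | C=C1C(O[Si](C)(C)C)=C[C@H]2C(=C)CC[C@H]3C(=C)C(=O)O[C@@H]3[C@H]21
F4 | step 3 | 2α,3α-epoxy-3-trimethylsilyloxy intermediate (silyloxy-oxirane) | C=C1[C@]2(O[Si](C)(C)C)O[C@@H]2[C@H]3C(=C)CC[C@H]4C(=C)C(=O)O[C@@H]4[C@@H]13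
F5 | step 3 | 2α-trimethylsilyloxy-dehydrozaluzanin C | C=C1C(=O)[C@H](O[Si](C)(C)C)[C@H]2C(=C)CC[C@H]3C(=C)C(=O)O[C@@H]3[C@H]21
F0 | step 1 | none | none
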